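The route rests on disconnecting the lactone ring bond O1–C2 together with the exocyclic C2–C1′ bond. A rhodium carbenoid generated at C2 from an acyclic α-diazo ester is captured by the oxygen of a tethered, enantiopure secondary allylic ether; the five-membered oxonium ylide thus closed (O1–C2) undergoes [2,3]-sigmatropic rearrangement, which forges C2–C1′ and sets both stereocentres in one operation. The feature exploited is the fully substituted, oxygen-bearing C2 of the oxolane ring adjacent to the carboxy-bearing C1′: the transposed propenyl group is a latent C1′ carboxyl, and ring C5 is raised to the lactone carbonyl afterwards by RuO4. The (R)-malate is attached last.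

Key step: step 7

Remark on the chemistry: locants used throughout are O1, C2 (quaternary), C3, C4, C5 (carbonyl) for the lactone ring and C1′ for the side-chain CH that carries a carboxyl group; the target is read as 2R,1′R with an (R)-malate 1-ester, and all numbered starting materials are assumed to be commercially available.

Step 1
Reactants: 1 10-bromodecan-1-ol; 2 tert-butyl(chloro)dimethylsilane
Product: 3 [(10-bromodecyl)oxy](tert-butyl)dimethylsilane
Conditions: TBSCl, imidazole, CH2Cl2, 0 °C to rt
Reagents that add atoms: tert-butyl(chloro)dimethylsilane (2), CC(C)(C)[Si](C)(C)Cl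
Why: Imidazole-promoted silylation (silyl ether protection) masks the chain-end oxygen as a group that should tolerate the organolithium, hydride, enolate, carbenoid and RuO4 steps that follow.

Step 2
Reactants: 3 [(10-bromodecyl)oxy](tert-butyl)dimethylsilane; 4 (R)-but-3-yn-2-ol
Product: 5 (2R)-14-[(tert-butyldimethylsilyl)oxy]tetradec-3-yn-2-ol
Conditions: 4, n-BuLi (2.1 equiv), THF, −78 to 0 °C; then 3, DMPU, 0 °C to rt; H2O quench
Reagents that add atoms: (R)-but-3-yn-2-ol (4), C[C@@H](O)C#C
Why: SN2 alkylation of the alkynol dianion occurs at the acetylide carbon, which is far more nucleophilic than the lithium alkoxide, and the carbinol stereocentre brought in with 4 is not touched.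

Step 3
Reactants: 5 (2R)-14-[(tert-butyldimethylsilyl)oxy]tetradec-3-yn-2-ol
Product: 6 (2R,3E)-14-[(tert-butyldimethylsilyl)oxy]tetradec-3-en-2-ol
Conditions: LiAlH4, THF, 0 °C to reflux; aqueous Rochelle salt work-up
Reagents that add atoms: none
Why: Hydroxyl-directed trans-hydroalumination of the propargylic alcohol (LiAlH4 reduction of a propargylic alcohol) should give only the E-alkene after protonolysis, with the silyl ether and the carbinol centre unchanged.

Step 4
Reactants: 6 (2R,3E)-14-[(tert-butyldimethylsilyl)oxy]tetradec-3-en-2-ol; 7 1-bromo-3-chloropropane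
Product: 8 tert-butyl{[(11E,13R)-13-(3-chloropropoxy)tetradec-11-en-1-yl]oxy}dimethylsilane
Conditions: NaH, DMF, 0 °C; then 7 (3 equiv), 0 °C to rt
Reagents that add atoms: 1-bromo-3-chloropropane (7), ClCCCBr
Why: Williamson ether synthesis at the bromide terminus (bromide is displaced much faster than chloride) installs the three-carbon tether; the C–O bond of the stereocentre is not broken, so its configuration is retained.

Step 5
Reactants: 8 tert-butyl{[(11E,13R)-13-(3-chloropropoxy)tetradec-11-en-1-yl]oxy}dimethylsilane; 9 tert-butyl 3-oxobutanoate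
Product: 10 tert-butyl 2-acetyl-5-{[(2R,3E)-14-[(tert-butyldimethylsilyl)oxy]tetradec-3-en-2-yl]oxy}pentanoate (both epimers at C2 of the pentanoate)
Conditions: 9 (3 equiv), K2CO3, NaI (cat.), DMF, 70 °C
Reagents that add atoms: tert-butyl 3-oxobutanoate (9), CC(=O)CC(=O)OC(C)(C)C
Why: Acetoacetic ester C-alkylation with Finkelstein activation of the primary chloride should proceed cleanly with excess enolate to limit dialkylation; the new α-centre forms unselectively but becomes sp2 in step 6.

Step 6
Reactants: 10 tert-butyl 2-acetyl-5-{[(2R,3E)-14-[(tert-butyldimethylsilyl)oxy]tetradec-3-en-2-yl]oxy}pentanoate; 11 4-acetamidobenzenesulfonyl azide (p-ABSA)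
Product: 12 tert-butyl 2-diazo-5-{[(2R,3E)-14-[(tert-butyldimethylsilyl)oxy]tetradec-3-en-2-yl]oxy}pentanoate
Conditions: p-ABSA, DBU, MeCN, 0 °C to rt
Reagents that add atoms: 4-acetamidobenzenesulfonyl azide (11), CC(=O)Nc1ccc(cc1)S(=O)(=O)N=[N+]=[N-]
Why: Deacylative Regitz diazo transfer: the enolate adds to the sulfonyl azide and the adduct fragments with transfer of the acetyl group to the sulfonamide nitrogen, leaving the α-alkyl-α-diazo ester.

Step 7
Reactants: 12 tert-butyl 2-diazo-5-{[(2R,3E)-14-[(tert-butyldimethylsilyl)oxy]tetradec-3-en-2-yl]oxy}pentanoate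
Product: 14 tert-butyl (2R)-2-[(2E,4S)-14-[(tert-butyldimethylsilyl)oxy]tetradec-2-en-4-yl]oxolane-2-carboxylate, via oxonium ylide 13 (not isolated)
Conditions: Rh2(OPiv)4 (dirhodium tetrapivalate, 1 mol %), CH2Cl2, −78 °C to rt, slow addition of 12
Reagents that add atoms: none
Why: Rh2(OPiv)4 turns the diazo ester into an electrophilic rhodium carbenoid at C2, which is attacked by a lone pair of the tethered ether oxygen (five-membered ring closure, 5-exo with respect to the Rh=C bond, forming O1–C2) to give oxonium ylide 13; its [2,3]-sigmatropic rearrangement through a five-membered envelope transition state then forms C2–C1′, breaks the O–CH(CH3) bond and transposes the alkene into an (E)-propenyl group. The closest known reactions are the tandem oxonium ylide formation/[2,3]-rearrangements of allyl ethers tethered to diazoketones, α-diazo-β-keto esters and diazoacetates. C1′ is controlled by suprafacial 1,3-chirality transfer from the (R)-carbinol carbon, whose methyl group sits pseudo-equatorial in the envelope (hence the new E-alkene and the 4S centre of the side chain). C2 is controlled by the placement of the allyl unit outside the oxolane ring, over the planar ester enolate instead of over the ring CH2 (ester endo), which with the E-alkene puts the long chain next to the flat ester and should give 2R. The step needs ylide formation to outrun the 1,2-hydride shift from C3 and the [2,3]-shift to beat a [1,2]-shift: the first is secured by the five-membered proximity of the ether oxygen together with the bulky pivalate ligands and low temperature known to suppress β-hydride migration of α-alkyl-α-diazo esters, the second by the allylic nature of the migrating group.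

Step 8
Reactants: 14 tert-butyl (2R)-2-[(2E,4S)-14-[(tert-butyldimethylsilyl)oxy]tetradec-2-en-4-yl]oxolane-2-carboxylate
Product: 15 (2R)-2-[(2R)-2-(tert-butoxycarbonyl)-5-oxooxolan-2-yl]-12-[(tert-butyldimethylsilyl)oxy]dodecanoic acid
Conditions: RuCl3·xH2O (5 mol %), NaIO4 (excess), CCl4/MeCN/H2O, rt
Reagents that add atoms: sodium periodate, [Na+].[O-]I(=O)(=O)=O; water, O
Why: Catalytic RuO4 oxidation should cleave the propenyl group to the C1′ carboxylic acid and, as in the known oxidation of cyclic ethers to lactones, convert the only ether CH2 (ring C5, since C2 is fully substituted) into the lactone carbonyl, with no bond to either stereocentre broken.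

Step 9
Reactants: 15 (2R)-2-[(2R)-2-(tert-butoxycarbonyl)-5-oxooxolan-2-yl]-12-[(tert-butyldimethylsilyl)oxy]dodecanoic acid
Product: 16 (2R)-2-[(2R)-2-(tert-butoxycarbonyl)-5-oxooxolan-2-yl]-12-hydroxydodecanoic acid
Conditions: HF·pyridine, THF, 0 °C to rt
Reagents that add atoms: none
Why: Fluoride-driven desilylation, under mildly acidic conditions, should free the primary alcohol and leave the tert-butyl ester, the lactone and the base-sensitive C1′ centre untouched.

Step 10
Reactants: 17 (R)-malic acid; 18 trifluoroacetic anhydride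
Product: 19 (3R)-2,5-dioxooxolan-3-yl trifluoroacetate
Conditions: neat (CF3CO)2O, 0 °C to rt; volatiles removed in vacuo
Reagents that add atoms: trifluoroacetic anhydride (18), O=C(OC(=O)C(F)(F)F)C(F)(F)F
Why: Trifluoroacetylation of the hydroxyl and cyclodehydration of the 1,4-diacid via mixed anhydrides give the activated cyclic anhydride without breaking any bond to the stereocentre, so the R configuration is kept.

Step 11
Reactants: 16 (2R)-2-[(2R)-2-(tert-butoxycarbonyl)-5-oxooxolan-2-yl]-12-hydroxydodecanoic acid; 19 (3R)-2,5-dioxooxolan-3-yl trifluoroacetate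
Product: 21 (2R)-2-[(2R)-2-(tert-butoxycarbonyl)-5-oxooxolan-2-yl]-12-{[(2R)-3-carboxy-2-hydroxypropanoyl]oxy}dodecanoic acid, via trifluoroacetate ester 20 (not isolated)
Conditions: 19 (1.5 equiv), THF, rt; then H2O, rt
Reagents that add atoms: (3R)-2,5-dioxooxolan-3-yl trifluoroacetate (19), O=C1C[C@@H](OC(=O)C(F)(F)F)C(=O)O1
Why: Regioselective alcoholysis of the unsymmetrical anhydride at the carbonyl next to the electron-poor trifluoroacetoxy-bearing carbon should give the malate 1-ester, and the labile trifluoroacetate is hydrolysed during the aqueous work-up, while the hindered free acid of 16 does not compete with the primary alcohol.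

Step 12
Reactants: 21 (2R)-2-[(2R)-2-(tert-butoxycarbonyl)-5-oxooxolan-2-yl]-12-{[(2R)-3-carboxy-2-hydroxypropanoyl]oxy}dodecanoic acid
Product: 22 (2R)-2-[(1R)-1-carboxy-11-{[(2R)-3-carboxy-2-hydroxypropanoyl]oxy}undecyl]-5-oxooxolane-2-carboxylic acid
Conditions: CF3CO2H/CH2Cl2 (1:1), rt; evaporation
Reagents that add atoms: none
Why: Acidolysis of the tert-butyl ester (loss of isobutene through the tert-butyl cation) under anhydrous acid should leave the lactone, the malate ester and all three stereocentres intact.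

Compound list
1 | 10-bromodecan-1-ol | OCCCCCCCCCCBr | starting material
2 | tert-butyl(chloro)dimethylsilane | CC(C)(C)[Si](C)(C)Cl | starting material
3 | [(10-bromodecyl)oxy](tert-butyl)dimethylsilane | CC(C)(C)[Si](C)(C)OCCCCCCCCCCBr | intermediate
4 | (R)-but-3-yn-2-ol | C[C@@H](O)C#C | starting material
5 | (2R)-14-[(tert-butyldimethylsilyl)oxy]tetradec-3-yn-2-ol | C[C@@H](O)C#CCCCCCCCCCCO[Si](C)(C)C(C)(C)C | intermediate
6 | (2R,3E)-14-[(tert-butyldimethylsilyl)oxy]tetradec-3-en-2-ol | C[C@@H](O)/C=C/CCCCCCCCCCO[Si](C)(C)C(C)(C)C | intermediate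
7 | 1-bromo-3-chloropropane | ClCCCBr | starting material
8 | tert-butyl{[(11E,13R)-13-(3-chloropropoxy)tetradec-11-en-1-yl]oxy}dimethylsilane | ClCCCO[C@H](C)/C=C/CCCCCCCCCCO[Si](C)(C)C(C)(C)C | intermediate
9 | tert-butyl 3-oxobutanoate | CC(=O)CC(=O)OC(C)(C)C | starting material
10 | tert-butyl 2-acetyl-5-{[(2R,3E)-14-[(tert-butyldimethylsilyl)oxy]tetradec-3-en-2-yl]oxy}pentanoate (epimers at C2) | CC(=O)C(CCCO[C@H](C)/C=C/CCCCCCCCCCO[Si](C)(C)C(C)(C)C)C(=O)OC(C)(C)C | intermediate
11 | 4-acetamidobenzenesulfonyl azide | CC(=O)Nc1ccc(cc1)S(=O)(=O)N=[N+]=[N-] | starting material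
12 | tert-butyl 2-diazo-5-{[(2R,3E)-14-[(tert-butyldimethylsilyl)oxy]tetradec-3-en-2-yl]oxy}pentanoate | CC(C)(C)OC(=O)C(=[N+]=[N-])CCCO[C@H](C)/C=C/CCCCCCCCCCO[Si](C)(C)C(C)(C)C | intermediate
13 | 2-(tert-butoxycarbonyl)-1-[(2R,3E)-14-[(tert-butyldimethylsilyl)oxy]tetradec-3-en-2-yl]oxolan-1-ium-2-ide (oxonium ylide) | CC(C)(C)OC(=O)[C-]1CCC[O+]1[C@H](C)/C=C/CCCCCCCCCCO[Si](C)(C)C(C)(C)C | intermediate
14 | tert-butyl (2R)-2-[(2E,4S)-14-[(tert-butyldimethylsilyl)oxy]tetradec-2-en-4-yl]oxolane-2-carboxylate | CC(C)(C)[Si](C)(C)OCCCCCCCCCC[C@@H](/C=C/C)[C@@]1(C(=O)OC(C)(C)C)CCCO1 | intermediate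
15 | (2R)-2-[(2R)-2-(tert-butoxycarbonyl)-5-oxooxolan-2-yl]-12-[(tert-butyldimethylsilyl)oxy]dodecanoic acid | CC(C)(C)[Si](C)(C)OCCCCCCCCCC[C@@H](C(=O)O)[C@@]1(C(=O)OC(C)(C)C)CCC(=O)O1 | intermediate
16 | (2R)-2-[(2R)-2-(tert-butoxycarbonyl)-5-oxooxolan-2-yl]-12-hydroxydodecanoic acid | OCCCCCCCCCC[C@@H](C(=O)O)[C@@]1(C(=O)OC(C)(C)C)CCC(=O)O1 | intermediate
17 | (R)-malic acid | O[C@H](CC(=O)O)C(=O)O | starting material
18 | trifluoroacetic anhydride | O=C(OC(=O)C(F)(F)F)C(F)(F)F | starting material
19 | (3R)-2,5-dioxooxolan-3-yl trifluoroacetate | O=C1C[C@@H](OC(=O)C(F)(F)F)C(=O)O1 | intermediate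
20 | (2R)-2-[(2R)-2-(tert-butoxycarbonyl)-5-oxooxolan-2-yl]-12-{[(2R)-3-carboxy-2-(trifluoroacetoxy)propanoyl]oxy}dodecanoic acid | O=C(O)C[C@@H](OC(=O)C(F)(F)F)C(=O)OCCCCCCCCCC[C@@H](C(=O)O)[C@@]1(C(=O)OC(C)(C)C)CCC(=O)O1 | intermediate
21 | (2R)-2-[(2R)-2-(tert-butoxycarbonyl)-5-oxooxolan-2-yl]-12-{[(2R)-3-carboxy-2-hydroxypropanoyl]oxy}dodecanoic acid | O=C(O)C[C@@H](O)C(=O)OCCCCCCCCCC[C@@H](C(=O)O)[C@@]1(C(=O)OC(C)(C)C)CCC(=O)O1 | intermediate
22 | (2R)-2-[(1R)-1-carboxy-11-{[(2R)-3-carboxy-2-hydroxypropanoyl]oxy}undecyl]-5-oxooxolane-2-carboxylic acid | O=C(O)C[C@@H](O)C(=O)OCCCCCCCCCC[C@@H](C(=O)O)[C@@]1(C(=O)O)CCC(=O)O1 | target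

Total step count: 12. Longest linear sequence: 11 steps (steps 1 to 9, 11 and 12); step 10 is a one-step side branch.

Steps most likely to fail

1. Step 7. The carbenoid may undergo 1,2-hydride shift from C3 to the α,β-unsaturated ester before the ether oxygen closes the ring. Facial discrimination in the rearrangement may also be poor (allyl unit over the ring instead of over the ester, or methyl pseudo-axial), which would erode the C2/C1′ configuration. The fallback sets out from 6 and comes back at 14, keeping the O1–C2 ring closure but using a carbenoid with no β-hydrogen. Alcohol 6 is cyanoethylated with acrylonitrile and catalytic benzyltrimethylammonium hydroxide to the β-alkoxy nitrile F1. A Blaise reaction with the zinc enolate of tert-butyl bromoacetate, followed by mild acid hydrolysis, gives the β-keto ester F2. Regitz diazo transfer (p-ABSA, Et3N) gives the α-diazo-β-keto ester F3. Rh2(OAc)4 (dirhodium tetraacetate) in CH2Cl2 then effects the well-precedented oxonium ylide formation/[2,3]-rearrangement to the 3-oxooxolane F4. The surplus C3 ketone is removed through the tosylhydrazone F5 by catecholborane reduction and NaOAc, which gives 14.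

2. Step 8. The silyl ether may be cleaved in the acidic aqueous oxidant and the liberated primary alcohol over-oxidised, or the oxidation of the electron-poor oxolane CH2 may stall. The fallback sets out from 14 and comes back at 15 by separating the two oxidations. Ozonolysis (O3, CH2Cl2, −78 °C; PPh3) gives the aldehyde F6. Pinnick oxidation (NaClO2, NaH2PO4, 2-methylbut-2-ene) gives the oxolane acid F7 without acid stress on the silyl ether. The ring C5 methylene alone is then oxidised with methyl(trifluoromethyl)dioxirane generated in situ under bicarbonate buffer, giving 15.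

3. Step 4. The hindered secondary alkoxide may dehydrohalogenate the dihalide instead of substituting it, leaving 6 unconverted. The fallback sets out from 6 and comes back at 10. O-Allylation with allyl bromide and NaH (an electrophile that cannot eliminate) gives the allyl ether F8. Hydroboration with 9-BBN, selective for the monosubstituted alkene, and NaOH/H2O2 give the primary alcohol F9. Appel iodination (I2, PPh3, imidazole) gives the iodide F10, which alkylates 9 (K2CO3, DMF) to give 10.

Further compounds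
F1 | step 7 | 3-{[(2R,3E)-14-[(tert-butyldimethylsilyl)oxy]tetradec-3-en-2-yl]oxy}propanenitrile | N#CCCO[C@H](C)/C=C/CCCCCCCCCCO[Si](C)(C)C(C)(C)C
F2 | step 7 | tert-butyl 5-{[(2R,3E)-14-[(tert-butyldimethylsilyl)oxy]tetradec-3-en-2-yl]oxy}-3-oxopentanoate | CC(C)(C)OC(=O)CC(=O)CCO[C@H](C)/C=C/CCCCCCCCCCO[Si](C)(C)C(C)(C)C
F3 | step 7 | tert-butyl 2-diazo-5-{[(2R,3E)-14-[(tert-butyldimethylsilyl)oxy]tetradec-3-en-2-yl]oxy}-3-oxopentanoate | CC(C)(C)OC(=O)C(=[N+]=[N-])C(=O)CCO[C@H](C)/C=C/CCCCCCCCCCO[Si](C)(C)C(C)(C)C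
F4 | step 7 | tert-butyl (2S)-2-[(2E,4S)-14-[(tert-butyldimethylsilyl)oxy]tetradec-2-en-4-yl]-3-oxooxolane-2-carboxylate | CC(C)(C)[Si](C)(C)OCCCCCCCCCC[C@@H](/C=C/C)[C@@]1(C(=O)OC(C)(C)C)C(=O)CCO1
F5 | step 7 | tert-butyl (2S)-2-[(2E,4S)-14-[(tert-butyldimethylsilyl)oxy]tetradec-2-en-4-yl]-3-[2-(4-methylbenzenesulfonyl)hydrazinylidene]oxolane-2-carboxylate | CC(C)(C)[Si](C)(C)OCCCCCCCCCC[C@@H](/C=C/C)[C@@]1(C(=O)OC(C)(C)C)C(=NNS(=O)(=O)c2ccc(C)cc2)CCO1
F6 | step 8 | tert-butyl (2R)-2-[(2R)-12-[(tert-butyldimethylsilyl)oxy]-1-oxododecan-2-yl]oxolane-2-carboxylate | CC(C)(C)[Si](C)(C)OCCCCCCCCCC[C@@H](C=O)[C@@]1(C(=O)OC(C)(C)C)CCCO1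
F7 | step 8 | (2R)-2-[(2R)-2-(tert-butoxycarbonyl)oxolan-2-yl]-12-[(tert-butyldimethylsilyl)oxy]dodecanoic acid | CC(C)(C)[Si](C)(C)OCCCCCCCCCC[C@@H](C(=O)O)[C@@]1(C(=O)OC(C)(C)C)CCCO1
F8 | step 4 | tert-butyldimethyl{[(11E,13R)-13-(prop-2-en-1-yloxy)tetradec-11-en-1-yl]oxy}silane | C=CCO[C@H](C)/C=C/CCCCCCCCCCO[Si](C)(C)C(C)(C)C
F9 | step 4 | 3-{[(2R,3E)-14-[(tert-butyldimethylsilyl)oxy]tetradec-3-en-2-yl]oxy}propan-1-ol | OCCCO[C@H](C)/C=C/CCCCCCCCCCO[Si](C)(C)C(C)(C)C
F10 | step 4 | tert-butyl{[(11E,13R)-13-(3-iodopropoxy)tetradec-11-en-1-yl]oxy}dimethylsilane | ICCCO[C@H](C)/C=C/CCCCCCCCCCO[Si](C)(C)C(C)(C)C
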